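**Strategy.** Ring C is read as a Diels–Alder retron (gibberellane numbering): C8–C9 and C11–C12 are the two bonds of a cyclohexene made from the diene C8=C14–C13(OSi)=C12 and the vinyl group C9=C11. Because C8 and C9 are also joined through C6–C5–C10, an intramolecular cycloaddition closes rings B and C at once, sets quaternary C8 and C9 from the ring A stereotriad, and delivers the C13 oxygen as a silyl enol ether. The precursor is a monocyclic ring A triester carrying a vinyl group at C10 and a 2-silyloxy dienyl side chain at C5. Ring D follows by ketyl–alkyne cyclisation. Ring A chirality comes from one chiral-base desymmetrisation of a meso diester.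

Key step: step 10

Remark: compounds 1 and 8 are taken as catalogue chemicals, and the enantiomer of the chiral amide needed in step 3 is fixed in a first screen. The target is named here as the gibberellin triacid ent-13-hydroxygibberell-16-ene-7,19,20-trioic acid.

Step 1
Reactants: 1 dimethyl 2-methylisophthalate
Product: 2 2-[2,6-bis(methoxycarbonyl)phenyl]acetic acid
Conditions: LDA, THF, −78 °C; CO2 (g); 1 M HCl
Reagents that add atoms: carbon dioxide, O=C=O
Why: Lateral (benzylic) lithiation of an ortho-toluate, doubly activated here by two ortho esters, followed by carboxylation of the benzylic anion gives the arylacetic acid (future C6–C7); no stereocenter is formed.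

Step 2
Reactants: 2 2-[2,6-bis(methoxycarbonyl)phenyl]acetic acid
Product: 3 all-cis (meso) 2-[2,6-bis(methoxycarbonyl)cyclohexyl]acetic acid
Conditions: H2 (60 bar), 5% Rh/Al2O3, AcOH, 50 °C
Reagents that add atoms: none
Why: Heterogeneous arene hydrogenation delivers all hydrogens from the catalyst face, so the 1,2,3-trisubstituted ring should form as the all-cis, meso cyclohexane with the esters untouched.

Step 3
Reactants: 3 all-cis (meso) 2-[2,6-bis(methoxycarbonyl)cyclohexyl]acetic acid
Product: 4 2-[2,6-bis(methoxycarbonyl)-2-methylcyclohexyl]acetic acid (C4 quaternary; both esters cis to the acetic acid arm, methyl trans)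
Conditions: C2-symmetric lithium bis(1-phenylethyl)amide (2.2 equiv, from the amine and n-BuLi; the enantiomer that delivers 4), LiCl, THF, −78 °C; MeI, −78 → −40 °C; 1 M HCl
Reagents that add atoms: iodomethane, CI
Why: Enantioselective deprotonation of a meso diester by a chiral lithium amide (desymmetrising enolisation) removes one of the two enantiotopic α-hydrogens, which makes C5 a stereocenter, and the exocyclic enolate is methylated anti to the neighbouring acetate arm (held axial by allylic 1,3-strain), so C4 carries its ester cis and its methyl trans to that arm; the carboxylate arm is not enolised at −78 °C.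

Step 4
Reactants: 4 2-[2,6-bis(methoxycarbonyl)-2-methylcyclohexyl]acetic acid
Product: 5 2-[2-(1-hydroxyethyl)-2,6-bis(methoxycarbonyl)-6-methylcyclohexyl]acetic acid (carbinol epimers; hydroxyethyl trans to the arm)
Conditions: LDA (2.2 equiv), THF, −78 °C; CH3CHO, −78 °C; cold 1 M HCl
Reagents that add atoms: acetaldehyde, CC=O
Why: Aldol addition of the only remaining ester enolate (C10) to acetaldehyde, again anti to the C5 arm, gives quaternary C10 with its ester cis to the arm; the carbinol centre is removed in step 6.

Step 5
Reactants: 5 2-[2-(1-hydroxyethyl)-2,6-bis(methoxycarbonyl)-6-methylcyclohexyl]acetic acid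
Product: 6 dimethyl 1-(1-hydroxyethyl)-2-(2-methoxy-2-oxoethyl)-3-methylcyclohexane-1,3-dicarboxylate (triester alcohol)
Conditions: TMSCHN2, MeOH/toluene, 0 °C
Reagents that add atoms: trimethylsilyldiazomethane, C[Si](C)(C)C=[N+]=[N-]
Why: Methyl esterification of the carboxylic acid with trimethylsilyldiazomethane in methanol is chemoselective and touches no stereocenter.

Step 6
Reactants: 6 triester alcohol
Product: 7 dimethyl 2-(2-methoxy-2-oxoethyl)-1-methyl-3-vinylcyclohexane-1,3-dicarboxylate (ring A triester; all three ester-bearing groups cis, methyl and vinyl trans to the CH2CO2Me arm)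
Conditions: Burgess reagent, toluene, 70 °C
Reagents that add atoms: none
Why: Burgess dehydration (syn elimination through the sulfamate ester) can only remove a hydrogen of the methyl group because C10 is quaternary, so the vinyl group C9=C11 results.

Step 7
Reactants: 8 4,4-diethoxybut-1-yne
Product: 9 6,6-diethoxyhex-3-yn-2-one
Conditions: n-BuLi, THF, −78 °C; N-methoxy-N-methylacetamide, −78 → 0 °C; AcOH
Reagents that add atoms: N-methoxy-N-methylacetamide, CC(=O)N(C)OC
Why: Acylation of a lithium acetylide with a Weinreb amide stops at the ketone through the chelated tetrahedral intermediate.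

Step 8
Reactants: 7 ring A triester; 9 6,6-diethoxyhex-3-yn-2-one
Product: 10 methyl (E)-3-(2,2-diethoxyethyl)-5-oxo-2-[ring A]hex-3-enoate (enone; C6 epimer mixture; ring A = 2,6-bis(methoxycarbonyl)-2-methyl-6-vinylcyclohexyl)
Conditions: LDA, THF, −78 °C; DMPU, 9, −78 → 0 °C; AcOH; then Et3N (cat.), CH2Cl2, rt
Reagents that add atoms: none
Why: Michael addition of the lithium ester enolate (C6 is the only enolisable position of 7) to the ynone, favoured over 1,2-addition by the polar cosolvent and by warming so that any 1,2-adduct reverts, gives after protonation and amine equilibration the conjugated β,β-disubstituted enone in which the bulky C6 substituent should settle trans to the acetyl group (E); C6 forms as an epimer mixture that is corrected in step 14.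

Step 9
Reactants: 10 enone
Product: 11 methyl (3E)-5-(tert-butyldimethylsilyloxy)-3-(2,2-diethoxyethyl)-2-[ring A]hexa-3,5-dienoate (2-silyloxy diene; C6 epimer mixture)
Conditions: LiHMDS, TBSCl, DMPU, THF, −78 °C (in situ trapping)
Reagents that add atoms: tert-butyldimethylsilyl chloride, CC(C)(C)[Si](C)(C)Cl
Why: Kinetic enolisation of the methyl ketone at its unhindered methyl group by the bulky amide with in situ O-silylation gives the cross-conjugated 2-silyloxy diene with the C8=C14 geometry retained, the hindered C6–H being expected to react more slowly.

Step 10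
Reactants: 11 2-silyloxy diene
Product: 12 tricyclic cycloadduct (rings A, B and C; C13 tert-butyldimethylsilyl enol ether, C8 bearing CH2CH(OEt)2, cis B/C fusion, C6 epimer mixture)
Conditions: toluene (0.01 M), BHT, Et3N (trace), 185 °C, sealed tube
Reagents that add atoms: none
Why: Thermal, concerted suprafacial [4+2] cycloaddition of the diene C8=C14–C13(OTBS)=C12 across the unactivated vinyl group C9=C11; the closest known reaction type is the intramolecular Diels–Alder reaction of 2-silyloxy-1,3-dienes with tethered terminal alkenes (1,6,8-nonatriene class). Ring C (six-membered) is closed by the cycloaddition itself and ring B (five-membered) in fused mode by the three-atom tether C6–C5–C10 that links diene terminus C8 to dienophile carbon C9. C9 is controlled by ring A: with the vinyl and dienyl arms trans-diequatorial on the chair, the vinyl group should react through the rotamer in which C9=C11 eclipses the axial C10–CO2Me bond, so that C11 becomes pseudo-equatorial on the nascent trans-fused cyclopentane and ring C forms on the face of the C10 ester. C8 follows from the E geometry of C8=C14 (tether outside, acetal-bearing CH2 inside) together with the endo orientation of the tether, which gives the cis B/C fusion and puts the flat sp2 carbon C14 next to the axial C10 ester; the exo mode would give the trans-fused pair with the inside CH2 pressed against that ester. The step needs periselectivity over a 1,5-hydrogen shift of the inside CH2 and tolerance of the mixed C6 configuration; the quaternary C10, which holds the vinyl group close to the diene, and the small allylic strain of either C6 epimer (C6 is cis only to H14) are expected to secure both, C6 being corrected in step 14.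

Step 11
Reactants: 12 tricyclic cycloadduct
Product: 13 keto aldehyde (C13 ketone, C8–CH2CHO; C6 epimer mixture)
Conditions: 1 M HCl, THF, 0 °C → rt
Reagents that add atoms: water, O
Why: Aqueous acid hydrolyses the silyl enol ether to the C13 ketone and the diethyl acetal to the aldehyde in one operation (enol ether and acetal hydrolysis) without touching a stereocenter.

Step 12
Reactants: 13 keto aldehyde
Product: 14 keto alkyne (C13 ketone, C8–CH2C≡CH; C6 epimer mixture)
Conditions: dimethyl (1-diazo-2-oxopropyl)phosphonate, K2CO3, MeOH, 0 °C → rt
Reagents that add atoms: dimethyl (1-diazo-2-oxopropyl)phosphonate, COP(=O)(OC)C(=[N+]=[N-])C(C)=O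
Why: Seyferth–Gilbert homologation with the Ohira–Bestmann reagent converts the aldehyde into the terminal alkyne (C16≡C17) under carbonate conditions that leave the ketone alone, and any reversible intramolecular aldol adduct is funnelled back to the alkyne.

Step 13
Reactants: 14 keto alkyne
Product: 15 trimethyl ester of the target triacid (trimethyl ent-13-hydroxygibberell-16-ene-7,19,20-trioate), C6 epimer mixture
Conditions: SmI2 (4 equiv), HMPA, t-BuOH, THF, 0 °C
Reagents that add atoms: none
Why: Ketyl–alkyne reductive radical cyclisation: single-electron reduction of the C13 ketone gives a ketyl that closes 5-exo-dig on the alkyne, forming C13–C16, the tertiary alcohol and the exocyclic methylene, and because the new two-carbon bridge can only span from the C8 propargyl group, C13 is set by C8.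

Step 14
Reactants: 15 trimethyl ester of the target triacid, C6 epimer mixture
Product: 16 trimethyl ester of the target triacid (6β ester, single epimer)
Conditions: NaOMe (0.5 equiv), MeOH, 65 °C
Reagents that add atoms: none
Why: Base-mediated epimerisation through the C6 ester enolate should give the thermodynamically preferred ester, cis to H5 and remote from the axial C4 ester; no other centre is enolisable.

Step 15
Reactants: 16 trimethyl ester of the target triacid
Product: 17 target gibberellin triacid (ent-13-hydroxygibberell-16-ene-7,19,20-trioic acid)
Conditions: NaSEt (12 equiv), DMF, 90 °C; then 1 M HCl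
Reagents that add atoms: none
Why: SN2 demethylation of the three methyl esters by thiolate at the methyl carbon frees the hindered acids without touching the tertiary allylic alcohol, the exocyclic alkene or any stereocenter.

**Compound list**

1 | dimethyl 2-methylisophthalate | COC(=O)c1cccc(C(=O)OC)c1C | starting material
2 | 2-[2,6-bis(methoxycarbonyl)phenyl]acetic acid | COC(=O)c1cccc(C(=O)OC)c1CC(=O)O | intermediate
3 | all-cis (meso) 2-[2,6-bis(methoxycarbonyl)cyclohexyl]acetic acid | COC(=O)[C@H]1CCC[C@@H](C(=O)OC)[C@H]1CC(=O)O | intermediate
4 | 2-[2,6-bis(methoxycarbonyl)-2-methylcyclohexyl]acetic acid, esters cis to the arm, methyl trans | COC(=O)[C@H]1CCC[C@@](C)(C(=O)OC)[C@H]1CC(=O)O | intermediate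
5 | 2-[2-(1-hydroxyethyl)-2,6-bis(methoxycarbonyl)-6-methylcyclohexyl]acetic acid, carbinol epimers | CC(O)[C@]1(C(=O)OC)CCC[C@@](C)(C(=O)OC)[C@H]1CC(=O)O | intermediate
6 | dimethyl 1-(1-hydroxyethyl)-2-(2-methoxy-2-oxoethyl)-3-methylcyclohexane-1,3-dicarboxylate | CC(O)[C@]1(C(=O)OC)CCC[C@@](C)(C(=O)OC)[C@H]1CC(=O)OC | intermediate
7 | dimethyl 2-(2-methoxy-2-oxoethyl)-1-methyl-3-vinylcyclohexane-1,3-dicarboxylate (ring A triester) | C=C[C@]1(C(=O)OC)CCC[C@@](C)(C(=O)OC)[C@H]1CC(=O)OC | intermediate
8 | 4,4-diethoxybut-1-yne | C#CCC(OCC)OCC | starting material
9 | 6,6-diethoxyhex-3-yn-2-one | CC(=O)C#CCC(OCC)OCC | intermediate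
10 | (E)-enone, methyl 3-(2,2-diethoxyethyl)-5-oxo-2-[ring A]hex-3-enoate, C6 epimers | C=C[C@]1(C(=O)OC)CCC[C@@](C)(C(=O)OC)[C@H]1C(C(=O)OC)/C(CC(OCC)OCC)=C/C(C)=O | intermediate
11 | (3E)-2-silyloxy diene, C6 epimers | C=C[C@]1(C(=O)OC)CCC[C@@](C)(C(=O)OC)[C@H]1C(C(=O)OC)/C(CC(OCC)OCC)=C/C(=C)O[Si](C)(C)C(C)(C)C | intermediate
12 | tricyclic cycloadduct, C13 silyl enol ether, C6 epimers | CCOC(OCC)C[C@]23C=C(O[Si](C)(C)C(C)(C)C)CC[C@H]2[C@]1(C(=O)OC)CCC[C@@](C)(C(=O)OC)[C@H]1C3C(=O)OC | intermediate
13 | keto aldehyde, C6 epimers | O=CC[C@]23CC(=O)CC[C@H]2[C@]1(C(=O)OC)CCC[C@@](C)(C(=O)OC)[C@H]1C3C(=O)OC | intermediate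
14 | keto alkyne, C6 epimers | C#CC[C@]23CC(=O)CC[C@H]2[C@]1(C(=O)OC)CCC[C@@](C)(C(=O)OC)[C@H]1C3C(=O)OC | intermediate
15 | trimethyl ester of the target triacid, C6 epimers | C=C1C[C@]23C[C@@]1(O)CC[C@H]2[C@]1(C(=O)OC)CCC[C@@](C)(C(=O)OC)[C@H]1C3C(=O)OC | intermediate
16 | trimethyl ester of the target triacid, 6β ester | C=C1C[C@]23C[C@@]1(O)CC[C@H]2[C@]1(C(=O)OC)CCC[C@@](C)(C(=O)OC)[C@H]1[C@@H]3C(=O)OC | intermediate
17 | target gibberellin triacid, ent-13-hydroxygibberell-16-ene-7,19,20-trioic acid | C=C1C[C@]23C[C@@]1(O)CC[C@H]2[C@]1(C(=O)O)CCC[C@@](C)(C(=O)O)[C@H]1[C@@H]3C(=O)O | target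

**Count and risks**

Total step count: 15. Longest linear sequence: 14 steps (steps 1–6 and 8–15).

Steps most likely to fail:

Step 10. At 185 °C the diene may undergo a 1,5-hydrogen shift, the unactivated vinyl group may react too slowly, or the exo mode may leak to the trans-fused B/C isomer. The fallback sets out from 11 and comes back at 12. It leaves the concerted thermal manifold for a metal-templated stepwise cycloaddition: oxidative cyclisation of diene and alkene on a cationic monovalent rhodium centre, then reductive elimination (Rh(cod)2SbF6 with P(OCH(CF3)2)3, 1,2-dichloroethane, 60 °C). This operates on unactivated diene–ene pairs well below the temperature of the hydrogen shift; no new compound is formed.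

Step 9. The doubly activated C6–H may be removed in competition with a methyl hydrogen, giving the linear dienol ether, double-bond migration or loss of the E geometry. The fallback sets out from 10 and comes back at 13. Enolisation is made exhaustive instead of selective. LDA (2.3 equiv) in THF/DMPU at −78 → −40 °C removes first C6–H and then a methyl hydrogen, giving the dianion in the manner of acetoacetate dianions. TBSCl then silylates both oxygens to give the bis-silyl tetraene F3 (silyl ketene acetal at C6=C7 plus the 2-silyloxy diene). Heating as in step 10 gives the bis-silyl cycloadduct F4, and the aqueous HCl of step 11 hydrolyses ketene acetal, enol ether and acetal to 13.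

Step 3. The chiral amide may discriminate the enantiotopic α-hydrogens poorly, or proton exchange between the two ester sites may occur before methylation, giving low enantiomeric purity. The fallback sets out from 3 and comes back at 4. The meso compound is methylated without chiral control (LDA, MeI) and the racemic acid is resolved classically with the 1-phenylethylamine antipode that precipitates 4. The less soluble 1-phenylethylammonium salt of 4 F1 is crystallised and acidified to return 4, while the enantiomer of acid 4 F2 stays in the mother liquor.

Further compounds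
F1 | step 3 | 1-phenylethylammonium salt of 4 (amine stereochemistry not shown) | COC(=O)[C@H]1CCC[C@@](C)(C(=O)OC)[C@H]1CC(=O)[O-].CC([NH3+])c1ccccc1
F2 | step 3 | enantiomer of acid 4 | COC(=O)[C@@H]1CCC[C@](C)(C(=O)OC)[C@@H]1CC(=O)O
F3 | step 9 | bis-silyl tetraene (silyl ketene acetal and 2-silyloxy diene) | C=C[C@]1(C(=O)OC)CCC[C@@](C)(C(=O)OC)[C@H]1C(=C(OC)O[Si](C)(C)C(C)(C)C)C(CC(OCC)OCC)=CC(=C)O[Si](C)(C)C(C)(C)C
F4 | step 9 | bis-silyl cycloadduct | CCOC(OCC)C[C@]23C=C(O[Si](C)(C)C(C)(C)C)CC[C@H]2[C@]1(C(=O)OC)CCC[C@@](C)(C(=O)OC)[C@H]1C3=C(OC)O[Si](C)(C)C(C)(C)C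
F0 | step 10 | none | none
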